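**Plan**
- Retrosynthetic cuts: (i) the C3–H and C4–H bonds, back to a C3=C4 alkene in a 2,5-dihydrofuran; (ii) the O1–C5 bond, back to a 2-aryl-3-vinyl oxirane made of O1, C2 and C3 with C4=C5 as the vinyl group; (iii) the oxirane oxygen; (iv) the C3–C4 bond between a 3-arylpropynol and a 2-metallated allylarene.
- Forward order: a Sonogashira coupling and a copper-catalysed allylation give the two halves; anti-carbomagnesiation joins them at C3–C4; asymmetric epoxidation makes the three-membered ring O1/C2/C3; this ring is expanded by two atoms (C4, C5) to the oxolane ring in its 2,5-dihydro form; hydrogenation finishes.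
- Enabling feature: in the oxolane ring O1 lies between the aryl-bearing C2–H and an unsubstituted C5H2, and C3 and C4 each carry one carbon substituent and one hydrogen. O1–C2–C3 can therefore be stored as an oxirane whose C3 bears the C4=C5 vinyl unit, and O1 can move from C3 to C5 across the allyl system.
- Stereochemistry: C2 comes from the Sharpless epoxidation with L-(+)-diethyl tartrate and is kept because the C2–O1 bond is never broken. C3 and C4 come from syn addition of H2 to the face of C3=C4 opposite to the C2 aryl group, which gives the all-cis (2R,3R,4R) triad.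

Key step: step 6

Assumption: (3,4-dimethoxyphenyl)magnesium bromide (4) is bought as its THF solution; it can equally be made from 4-bromo-1,2-dimethoxybenzene and magnesium.

**Step 1**
Reactants: 1 5-iodo-1,2,3-trimethoxybenzene; 2 prop-2-yn-1-ol
Product: 3 3-(3,4,5-trimethoxyphenyl)prop-2-yn-1-ol
Conditions: PdCl2(PPh3)2 (2 mol %), CuI (4 mol %), Et3N, THF, rt
Reagents that add atoms: none
Why: Sonogashira coupling of an aryl iodide with a terminal alkyne, which tolerates the free propargylic hydroxyl group and involves no stereocenter.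

**Step 2**
Reactants: 4 (3,4-dimethoxyphenyl)magnesium bromide; 5 2,3-dibromoprop-1-ene
Product: 6 4-(2-bromoprop-2-en-1-yl)-1,2-dimethoxybenzene
Conditions: CuI (5 mol %), THF, −10 °C to rt
Reagents that add atoms: none
Why: Copper-catalysed allylic substitution of the allylic bromide by the aryl Grignard reagent (direct and allylic-shift attack give the same product), while the vinylic C–Br bond should stay intact.

**Step 3**
Reactants: 3 3-(3,4,5-trimethoxyphenyl)prop-2-yn-1-ol; 6 4-(2-bromoprop-2-en-1-yl)-1,2-dimethoxybenzene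
Product: 10 (2E)-2-[3-(3,4-dimethoxyphenyl)prop-1-en-2-yl]-3-(3,4,5-trimethoxyphenyl)prop-2-en-1-ol, via alkenylmagnesium bromide 7 (not isolated), via chloromagnesium alkynolate 8 (not isolated), via oxamagnesacycle 9 (not isolated)
Conditions: Mg, THF, 40 °C (6 to 7); MeMgCl (1.0 equiv), THF, 0 °C (3 to 8); 7 (2 equiv) added to 8, PhMe/THF, 80 °C; aq NH4Cl, 0 °C
Reagents that add atoms: none
Why: Chelation-controlled anti-carbomagnesiation of a propargylic alkoxide, in which the alkenyl group adds to the alkyne carbon next to CH2O and magnesium ends on the aryl-bearing carbon inside the five-membered chelate 9, so that protonation should give the E alkene with the aryl group trans to CH2OH.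

**Step 4**
Reactants: 10 (2E)-2-[3-(3,4-dimethoxyphenyl)prop-1-en-2-yl]-3-(3,4,5-trimethoxyphenyl)prop-2-en-1-ol
Product: 11 [(2S,3S)-2-[3-(3,4-dimethoxyphenyl)prop-1-en-2-yl]-3-(3,4,5-trimethoxyphenyl)oxiran-2-yl]methanol
Conditions: Ti(OiPr)4 (10 mol %), L-(+)-diethyl tartrate (12 mol %), t-BuOOH (2 equiv, isooctane), 4 Å MS, CH2Cl2, −20 °C; aq NaOH/brine work-up
Reagents that add atoms: tert-butyl hydroperoxide, CC(C)(C)OO
Why: Sharpless asymmetric epoxidation of a 2,3-disubstituted (E)-allylic alcohol; L-(+)-tartrate should deliver oxygen to the face that gives the (2S,3S)-oxirane, as for (E)-2-methyl-3-phenylprop-2-en-1-ol, and the homoallylic 1,1-disubstituted alkene should not react.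

**Step 5**
Reactants: 11 [(2S,3S)-2-[3-(3,4-dimethoxyphenyl)prop-1-en-2-yl]-3-(3,4,5-trimethoxyphenyl)oxiran-2-yl]methanol
Product: 12 tert-butyl{[(2S,3S)-2-[3-(3,4-dimethoxyphenyl)prop-1-en-2-yl]-3-(3,4,5-trimethoxyphenyl)oxiran-2-yl]methoxy}dimethylsilane
Conditions: TBSCl, imidazole, CH2Cl2, 0 °C to rt
Reagents that add atoms: tert-butyldimethylsilyl chloride, CC(C)(C)[Si](C)(C)Cl
Why: Silylation of the primary alcohol under mildly basic conditions should leave the acid-sensitive aryl vinyl oxirane intact and masks the hydroxyl group, which could otherwise open the oxirane or bind the copper catalyst in step 6.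

**Step 6**
Reactants: 12 tert-butyl{[(2S,3S)-2-[3-(3,4-dimethoxyphenyl)prop-1-en-2-yl]-3-(3,4,5-trimethoxyphenyl)oxiran-2-yl]methoxy}dimethylsilane
Product: 13 tert-butyl{[(2S)-4-[(3,4-dimethoxyphenyl)methyl]-2-(3,4,5-trimethoxyphenyl)-2,5-dihydrofuran-3-yl]methoxy}dimethylsilane
Conditions: Cu(hfacac)2 (copper bis(hexafluoroacetylacetonate), 5 mol %), PhMe, 110–150 °C, sealed tube
Reagents that add atoms: none
Why: The copper Lewis acid activates the oxirane and the tertiary, allylic C3–O bond opens through the s-cis conformer (formally an addition in the SN2′ sense that gives a six-membered alkoxy σ-allyl copper chelate), after which C–O bond formation at the CH2 terminus C5 gives the 2,5-dihydrofuran; the net change is a 1,3-shift of O1 from C3 to C5 and a two-atom expansion of the oxirane (O1, C2, C3) to the oxolane ring (O1, C2, C3, C4, C5). The closest known reaction type is the copper-catalysed rearrangement of vinyl oxiranes to 2,5-dihydrofurans. The five-membered ring closes by O1–C5 bond formation at the terminus of the C3–C4–C5 allyl unit, formally a 5-endo closure that the metal chelate makes feasible. No new stereocenter arises: the C2–O1 bond is never broken, so the configuration set at the aryl-bearing carbon in step 4 is carried over, while the C3 center is deliberately erased into the C3=C4 alkene. The step needs cleavage of the allylic C3–O bond in preference to the benzylic C2–O bond, and closure at C5 instead of a hydride shift; the tertiary allylic position, the soft copper catalyst in a non-polar solvent and the attenuated donor strength of the 3,4,5-trimethoxyphenyl group (twisted 4-methoxy group, two inductively withdrawing meta-methoxy groups) should secure this.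

**Step 7**
Reactants: 13 tert-butyl{[(2S)-4-[(3,4-dimethoxyphenyl)methyl]-2-(3,4,5-trimethoxyphenyl)-2,5-dihydrofuran-3-yl]methoxy}dimethylsilane
Product: 14 [(2S)-4-[(3,4-dimethoxyphenyl)methyl]-2-(3,4,5-trimethoxyphenyl)-2,5-dihydrofuran-3-yl]methanol
Conditions: TBAF, THF, 0 °C
Reagents that add atoms: none
Why: Fluoride-induced cleavage of the primary silyl ether under non-acidic conditions should spare the allylic and benzylic C2–O bond and the C2 configuration.

**Step 8**
Reactants: 14 [(2S)-4-[(3,4-dimethoxyphenyl)methyl]-2-(3,4,5-trimethoxyphenyl)-2,5-dihydrofuran-3-yl]methanol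
Product: 15 [(2R,3R,4R)-4-[(3,4-dimethoxyphenyl)methyl]-2-(3,4,5-trimethoxyphenyl)oxolan-3-yl]methanol
Conditions: H2 (1–4 bar), [Ir(cod)(PCy3)(py)]PF6 (5 mol %), CH2Cl2, 0 °C to rt
Reagents that add atoms: none
Why: Hydroxyl-assisted homogeneous hydrogenation of the tetrasubstituted C3=C4 alkene by a cationic iridium catalyst; syn addition of H2 to the ring face opposite to the C2 aryl group should place CH2OH at C3 and the benzyl group at C4 cis to the aryl group, which is the (2R,3R,4R) configuration.

**Compound list**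
1 | 5-iodo-1,2,3-trimethoxybenzene | COc1cc(I)cc(OC)c1OC | starting material
2 | prop-2-yn-1-ol | C#CCO | starting material
3 | 3-(3,4,5-trimethoxyphenyl)prop-2-yn-1-ol | OCC#Cc1cc(OC)c(OC)c(OC)c1 | intermediate
4 | (3,4-dimethoxyphenyl)magnesium bromide | COc1ccc([Mg]Br)cc1OC | starting material
5 | 2,3-dibromoprop-1-ene | C=C(Br)CBr | starting material
6 | 4-(2-bromoprop-2-en-1-yl)-1,2-dimethoxybenzene | C=C(Br)Cc1ccc(OC)c(OC)c1 | intermediate
7 | [3-(3,4-dimethoxyphenyl)prop-1-en-2-yl]magnesium bromide | C=C([Mg]Br)Cc1ccc(OC)c(OC)c1 | intermediate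
8 | chloromagnesium 3-(3,4,5-trimethoxyphenyl)prop-2-yn-1-olate | Cl[Mg]OCC#Cc1cc(OC)c(OC)c(OC)c1 | intermediate
9 | 4-[3-(3,4-dimethoxyphenyl)prop-1-en-2-yl]-3-(3,4,5-trimethoxyphenyl)-2,5-dihydro-1,2-oxamagnesole | C=C(Cc1ccc(OC)c(OC)c1)C1=C(c2cc(OC)c(OC)c(OC)c2)[Mg]OC1 | intermediate
10 | (2E)-2-[3-(3,4-dimethoxyphenyl)prop-1-en-2-yl]-3-(3,4,5-trimethoxyphenyl)prop-2-en-1-ol | OC/C(=C/c1cc(OC)c(OC)c(OC)c1)C(=C)Cc1ccc(OC)c(OC)c1 | intermediate
11 | [(2S,3S)-2-[3-(3,4-dimethoxyphenyl)prop-1-en-2-yl]-3-(3,4,5-trimethoxyphenyl)oxiran-2-yl]methanol | OC[C@]1(C(=C)Cc2ccc(OC)c(OC)c2)O[C@H]1c1cc(OC)c(OC)c(OC)c1 | intermediate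
12 | tert-butyl{[(2S,3S)-2-[3-(3,4-dimethoxyphenyl)prop-1-en-2-yl]-3-(3,4,5-trimethoxyphenyl)oxiran-2-yl]methoxy}dimethylsilane | CC(C)(C)[Si](C)(C)OC[C@]1(C(=C)Cc2ccc(OC)c(OC)c2)O[C@H]1c1cc(OC)c(OC)c(OC)c1 | intermediate
13 | tert-butyl{[(2S)-4-[(3,4-dimethoxyphenyl)methyl]-2-(3,4,5-trimethoxyphenyl)-2,5-dihydrofuran-3-yl]methoxy}dimethylsilane | CC(C)(C)[Si](C)(C)OCC1=C(Cc2ccc(OC)c(OC)c2)CO[C@H]1c1cc(OC)c(OC)c(OC)c1 | intermediate
14 | [(2S)-4-[(3,4-dimethoxyphenyl)methyl]-2-(3,4,5-trimethoxyphenyl)-2,5-dihydrofuran-3-yl]methanol | OCC1=C(Cc2ccc(OC)c(OC)c2)CO[C@H]1c1cc(OC)c(OC)c(OC)c1 | intermediate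
15 | [(2R,3R,4R)-4-[(3,4-dimethoxyphenyl)methyl]-2-(3,4,5-trimethoxyphenyl)oxolan-3-yl]methanol | COc1ccc(C[C@H]2CO[C@@H](c3cc(OC)c(OC)c(OC)c3)[C@H]2CO)cc1OC | target

Total step count: 8. Longest linear sequence: 7 steps (steps 1, 3, 4, 5, 6, 7, 8).

**Steps most likely to fail**

1. Step 6. Ionisation at the benzylic C2–O bond may compete with opening of the allylic C3–O bond, which would lead to a hydride shift to a ketone or to loss of configuration at C2; elimination to a dienol is a further risk. The fallback sets out from 12 and comes back to the route at 13. The oxirane is opened with LiBr and AcOH in THF at 0 °C to the thermodynamically preferred primary allylic bromide, (1S,2Z)-4-bromo-2-({[tert-butyl(dimethyl)silyl]oxy}methyl)-3-[(3,4-dimethoxyphenyl)methyl]-1-(3,4,5-trimethoxyphenyl)but-2-en-1-ol F1, without touching the C–O bond at the aryl-bearing carbon. Any E isomer should re-enter the Z/E equilibrium by bromide-mediated allylic transposition (LiBr, acetone). NaH in THF at 0 °C then closes the ring by intramolecular Williamson etherification of the Z isomer to 13. The ring is thus made by stepwise opening and closure of an open-chain bromo alcohol instead of by a one-step rearrangement.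

2. Step 8. Uptake of hydrogen at the tetrasubstituted alkene may be slow, which leaves room for migration of the double bond towards C2 (erosion of the C2 configuration), hydrogenolysis of the allylic and benzylic C2–O bond, or poor facial discrimination. The fallback sets out from 13, leaves out step 7 and comes back at 15. The silyl ether 13 is hydrogenated on a surface catalyst (H2, 50 bar, Rh/Al2O3, EtOAc), where only the C2 aryl group controls the face, to tert-butyl{[(2R,3R,4R)-4-[(3,4-dimethoxyphenyl)methyl]-2-(3,4,5-trimethoxyphenyl)oxolan-3-yl]methoxy}dimethylsilane F2. TBAF in THF then removes the silyl group to give 15.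

3. Step 3. Addition of the α-branched alkenyl Grignard reagent to the alkynolate may be sluggish, so that proton transfer from the benzylic CH2 groups or decomposition of the reagent at 80 °C competes. The fallback sets out from 3 (with 6) and comes back at 10. Hydroxyl-directed trans-hydrostannation of 3 (Bu3SnH, [Cp*RuCl]4 as catalyst, CH2Cl2, rt) should place tin on the carbon next to CH2OH and hydrogen trans to it, giving (2Z)-2-(tributylstannyl)-3-(3,4,5-trimethoxyphenyl)prop-2-en-1-ol F3. Stille coupling of this stannane with 6 (Pd(PPh3)4, copper thiophene-2-carboxylate CuO2CC4H3S, DMF, rt) should give 10 with retention of the alkene geometry.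

**Further compounds**
F1 | step 6 | (1S,2Z)-4-bromo-2-({[tert-butyl(dimethyl)silyl]oxy}methyl)-3-[(3,4-dimethoxyphenyl)methyl]-1-(3,4,5-trimethoxyphenyl)but-2-en-1-ol | BrC/C(Cc1ccc(OC)c(OC)c1)=C(/CO[Si](C)(C)C(C)(C)C)[C@@H](O)c1cc(OC)c(OC)c(OC)c1
F2 | step 8 | tert-butyl{[(2R,3R,4R)-4-[(3,4-dimethoxyphenyl)methyl]-2-(3,4,5-trimethoxyphenyl)oxolan-3-yl]methoxy}dimethylsilane | COc1ccc(C[C@H]2CO[C@@H](c3cc(OC)c(OC)c(OC)c3)[C@H]2CO[Si](C)(C)C(C)(C)C)cc1OC
F3 | step 3 | (2Z)-2-(tributylstannyl)-3-(3,4,5-trimethoxyphenyl)prop-2-en-1-ol | OC/C(=C/c1cc(OC)c(OC)c(OC)c1)[Sn](CCCC)(CCCC)CCCC
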